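**Plan**

- Retrosynthesis: cut C2–C3 of pyranone ring C (carbene C–H insertion) to reach diazoketone 9; remove N2 (diazo transfer) to reach methyl ketone 7; cut the benzylic C–O bond (Mitsunobu) to reach paeonol 6 and benzofuranylmethanol 5; open the furan ring (Sonogashira coupling–cyclisation) to reach iodophenol 1 and alkyne 2.
- Forward: the benzofuran ring is made first, the two halves are joined as an aryl benzyl ether, the diazo group is installed on the acetyl group, and ring C is closed last.
- Enabling feature: in 9 the future C2 is a CH2 that is benzylic, bonded to the aryl ether oxygen O1 of ring A and para to the benzofuran oxygen, so its C–H bonds are strongly hydridic. It lies 1,6 to the carbene carbon C3 (C3–C4–C4a–C8a–O1–C2), and the 1,5-position is O1, which has no hydrogen, so only six-membered insertion is possible.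
- Stereochemistry: the single stereocentre C2 (S) is set in the last step by a chiral dirhodium carboxylate that selects one of the two enantiotopic benzylic hydrogens; no later step can scramble it.

Key step: step 5

Assumption: the absolute sense of induction of the dirhodium catalyst cannot be assigned with certainty in advance. The enantiomer of Rh2(PTTL)4 that gives the (2S)-flavanone in a trial run is meant.

**Route**

Step 1
Reactants: 1 4-hydroxy-3-iodobenzaldehyde; 2 4-ethynylanisole (1-ethynyl-4-methoxybenzene)
Product: 4 2-(4-methoxyphenyl)-1-benzofuran-5-carbaldehyde, via ortho-alkynylphenol 3 (not isolated)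
Conditions: PdCl2(PPh3)2 (3 mol%), CuI (5 mol%), Et3N, DMF, degassed, 70 °C
Reagents that add atoms: none
Why: Sonogashira coupling at the aryl iodide gives the ortho-alkynylphenol 3, whose phenoxide (made more acidic by the para-formyl group) adds 5-endo-dig to the metal-activated alkyne under the same conditions to give the 2-arylbenzofuran (Sonogashira coupling–heteroannulation).

Step 2
Reactants: 4 2-(4-methoxyphenyl)-1-benzofuran-5-carbaldehyde
Product: 5 [2-(4-methoxyphenyl)-1-benzofuran-5-yl]methanol
Conditions: NaBH4, MeOH–THF, 0 °C
Reagents that add atoms: none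
Why: Borohydride reduction of the aryl aldehyde to the primary benzylic alcohol is chemoselective and leaves the benzofuran and the aryl ethers untouched.

Step 3
Reactants: 5 [2-(4-methoxyphenyl)-1-benzofuran-5-yl]methanol; 6 paeonol (1-(2-hydroxy-4-methoxyphenyl)ethan-1-one)
Product: 7 1-[4-methoxy-2-({[2-(4-methoxyphenyl)-1-benzofuran-5-yl]methyl}oxy)phenyl]ethan-1-one
Conditions: PPh3, DIAD, THF, 0 °C to rt
Reagents that add atoms: none
Why: Mitsunobu etherification: the PPh3–DIAD betaine is protonated by phenol 6 (pKa about 10), the primary benzylic alcohol is activated as its alkoxyphosphonium salt and displaced by the phenoxide oxygen in an SN2 step, which should give the aryl benzyl ether without touching the ketone.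

Step 4
Reactants: 7 1-[4-methoxy-2-({[2-(4-methoxyphenyl)-1-benzofuran-5-yl]methyl}oxy)phenyl]ethan-1-one
Product: 9 2-diazo-1-[4-methoxy-2-({[2-(4-methoxyphenyl)-1-benzofuran-5-yl]methyl}oxy)phenyl]ethan-1-one, via trifluoroacetyl ketone 8 (not isolated)
Conditions: LiN(SiMe3)2, THF, −78 °C; CF3CO2CH2CF3; aq. HCl work-up, crude 8 taken on; then MsN3, Et3N, H2O (1 equiv), MeCN, rt
Reagents that add atoms: methanesulfonyl azide, CS(=O)(=O)N=[N+]=[N-] (supplies the two diazo nitrogens of 9); 2,2,2-trifluoroethyl trifluoroacetate, O=C(OCC(F)(F)F)C(F)(F)F (supplies the CF3CO group of 8 only, which is split off again)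
Why: Regitz diazo transfer in its detrifluoroacetylative form: the kinetic methyl-ketone enolate is C-trifluoroacetylated (Claisen condensation), the activated 1,3-diketone 8 accepts the diazo group from the sulfonyl azide, and the trifluoroacetyl group leaves as the N-acylsulfonamide, which should give the terminal diazoketone under conditions that the benzyl ether and the benzofuran tolerate.

Step 5
Reactants: 9 2-diazo-1-[4-methoxy-2-({[2-(4-methoxyphenyl)-1-benzofuran-5-yl]methyl}oxy)phenyl]ethan-1-one
Product: 10 (2S)-7-methoxy-2-[2-(4-methoxyphenyl)-1-benzofuran-5-yl]-2,3-dihydro-4H-chromen-4-one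
Conditions: Rh2(PTTL)4 (dirhodium tetrakis[N-phthaloyl-tert-leucinate], 1 mol%) as the antipode that leads to (2S)-10, CH2Cl2, 4 Å MS, 0 °C, 9 added by syringe pump to high dilution (about 0.01 M); neutral work-up (filtration through silica, no base)
Reagents that add atoms: none
Why: The dirhodium tetracarboxylate (both metals divalent) takes N2 out of 9 and gives an electrophilic rhodium-bound α-keto carbene at C3, which inserts into one of the two enantiotopic benzylic C–H bonds of the OCH2 group through a three-centre, hydride-transfer-like transition state, so that the C2–C3 bond forms, the hydrogen ends on C3 and the catalyst is released. The closest known reaction type is the chiral dirhodium carboxylate-catalysed intramolecular C–H insertion of 2-alkoxyaryl α-diazoketones to chroman-4-ones, a member of the general class of carbene insertions into C–H bonds next to ether oxygen. Ring C closes in the 1,6-insertion mode (six-membered ring O1–C2–C3–C4–C4a–C8a), and the normally preferred 1,5-mode does not exist here because the fifth atom is O1, which has no hydrogen. The only stereocentre, C2, is controlled by the catalyst: the chiral pocket of the four N-phthaloyl-tert-leucinate ligands selects one enantiotopic hydrogen and the insertion goes with retention, which should give the (2S)-flavanone with the appropriate catalyst antipode. The step needs chemoselectivity for C–H insertion over attack of the carbene on the lone pair of O1 (five-membered oxonium ylide, then Stevens 1,2-benzyl shift to a 2-benzylbenzofuran-3-one) and over intermolecular cyclopropanation of the benzofuran C2=C3 bond. The first is secured by the low basicity of O1 (its lone pair is delocalised into the ortho-acyl ring A), by the strongly hydridic C–H bond (benzylic, α to oxygen, para to the benzofuran oxygen), by the use of a rhodium carboxylate instead of a copper catalyst and by the unsubstituted acceptor-only carbene, the second by slow addition at high dilution.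

**Compound list**

1 | 4-hydroxy-3-iodobenzaldehyde | O=Cc1ccc(O)c(I)c1 | starting material
2 | 4-ethynylanisole | C#Cc1ccc(OC)cc1 | starting material
3 | 4-hydroxy-3-[(4-methoxyphenyl)ethynyl]benzaldehyde | O=Cc1ccc(O)c(C#Cc2ccc(OC)cc2)c1 | intermediate
4 | 2-(4-methoxyphenyl)-1-benzofuran-5-carbaldehyde | COc1ccc(-c2cc3cc(C=O)ccc3o2)cc1 | intermediate
5 | [2-(4-methoxyphenyl)-1-benzofuran-5-yl]methanol | COc1ccc(-c2cc3cc(CO)ccc3o2)cc1 | intermediate
6 | paeonol, 1-(2-hydroxy-4-methoxyphenyl)ethan-1-one | CC(=O)c1ccc(OC)cc1O | starting material
7 | 1-[4-methoxy-2-({[2-(4-methoxyphenyl)-1-benzofuran-5-yl]methyl}oxy)phenyl]ethan-1-one | COc1ccc(-c2cc3cc(COc4cc(OC)ccc4C(C)=O)ccc3o2)cc1 | intermediate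
8 | 4,4,4-trifluoro-1-[4-methoxy-2-({[2-(4-methoxyphenyl)-1-benzofuran-5-yl]methyl}oxy)phenyl]butane-1,3-dione | COc1ccc(-c2cc3cc(COc4cc(OC)ccc4C(=O)CC(=O)C(F)(F)F)ccc3o2)cc1 | intermediate
9 | 2-diazo-1-[4-methoxy-2-({[2-(4-methoxyphenyl)-1-benzofuran-5-yl]methyl}oxy)phenyl]ethan-1-one | COc1ccc(-c2cc3cc(COc4cc(OC)ccc4C(=O)C=[N+]=[N-])ccc3o2)cc1 | intermediate
10 | (2S)-7-methoxy-2-[2-(4-methoxyphenyl)-1-benzofuran-5-yl]-2,3-dihydro-4H-chromen-4-one | COc1ccc(-c2cc3cc([C@@H]4CC(=O)c5ccc(OC)cc5O4)ccc3o2)cc1 | target

**Summary**

Total steps: 5. Longest linear sequence: 5 steps (1 → 4 → 5 → 7 → 9 → 10).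

Steps most likely to fail:

1. Step 5 (C–H insertion). The carbene may be captured by the ether oxygen and rearrange by a 1,2-benzyl shift instead of inserting. Discrimination between the two enantiotopic hydrogens may also be poor, because an acceptor-only carbene reacts through an early transition state, or because the insertion becomes a stepwise hydride transfer. Fallback (asymmetric conjugate arylation, a different bond construction): it sets out from 2 and rejoins the route at 10. Alkyne 2 is coupled with 4-bromo-2-iodophenol (Oc1ccc(Br)cc1I) under the conditions of step 1, the iodide reacting selectively, to give 5-bromo-2-(4-methoxyphenyl)-1-benzofuran F1. Bromine–lithium exchange (n-BuLi, THF, −78 °C), quenching with B(OiPr)3 and aqueous HCl should give [2-(4-methoxyphenyl)-1-benzofuran-5-yl]boronic acid F2. Conjugate addition of F2 to commercial 7-methoxy-4H-chromen-4-one (COc1ccc2C(=O)C=COc2c1) follows, with Pd(OCOCF3)2, the 4-tert-butyl-2-(pyridin-2-yl)-4,5-dihydrooxazole ligand (enantiomer chosen for the (S)-series), NH4PF6 and H2O in ClCH2CH2Cl at 60 °C, and should give 10.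

2. Step 4 (diazo transfer). Incomplete C-trifluoroacetylation of the hindered ortho-alkoxy aryl ketone enolate, or loss of the diazoketone during the aqueous base stage and chromatography, may lower the throughput. Fallback (acylation of diazomethane instead of diazo transfer): it sets out from 5 and rejoins at 9. Alcohol 5 is coupled with methyl 2-hydroxy-4-methoxybenzoate (COC(=O)c1ccc(OC)cc1O) under Mitsunobu conditions (PPh3, DIAD, THF) to give methyl 4-methoxy-2-({[2-(4-methoxyphenyl)-1-benzofuran-5-yl]methyl}oxy)benzoate F3. Saponification (LiOH, THF–H2O) gives 4-methoxy-2-({[2-(4-methoxyphenyl)-1-benzofuran-5-yl]methyl}oxy)benzoic acid F4. Neutral activation with 1-chloro-N,N,2-trimethylprop-1-en-1-amine in CH2Cl2, which avoids acid cleavage of the electron-rich benzyl ether, gives 4-methoxy-2-({[2-(4-methoxyphenyl)-1-benzofuran-5-yl]methyl}oxy)benzoyl chloride F5. Excess CH2N2 in Et2O at 0 °C should then give 9.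

3. Step 3 (Mitsunobu). The intramolecularly hydrogen-bonded phenol may protonate the betaine slowly, so that the activated benzylic alcohol alkylates the hydrazine dicarboxylate instead. Fallback (SN2 alkylation through a benzylic halide): it sets out from 5 and 6 and rejoins at 7. Alcohol 5 is converted with PBr3 (CH2Cl2, 0 °C) into 5-(bromomethyl)-2-(4-methoxyphenyl)-1-benzofuran F6, which is used crude to alkylate paeonol 6 (K2CO3, DMF, 50 °C) and should give 7.

**Further compounds**

F1 | step 5 | 5-bromo-2-(4-methoxyphenyl)-1-benzofuran | COc1ccc(-c2cc3cc(Br)ccc3o2)cc1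
F2 | step 5 | [2-(4-methoxyphenyl)-1-benzofuran-5-yl]boronic acid | COc1ccc(-c2cc3cc(B(O)O)ccc3o2)cc1
F3 | step 4 | methyl 4-methoxy-2-({[2-(4-methoxyphenyl)-1-benzofuran-5-yl]methyl}oxy)benzoate | COc1ccc(-c2cc3cc(COc4cc(OC)ccc4C(=O)OC)ccc3o2)cc1
F4 | step 4 | 4-methoxy-2-({[2-(4-methoxyphenyl)-1-benzofuran-5-yl]methyl}oxy)benzoic acid | COc1ccc(-c2cc3cc(COc4cc(OC)ccc4C(=O)O)ccc3o2)cc1
F5 | step 4 | 4-methoxy-2-({[2-(4-methoxyphenyl)-1-benzofuran-5-yl]methyl}oxy)benzoyl chloride | COc1ccc(-c2cc3cc(COc4cc(OC)ccc4C(=O)Cl)ccc3o2)cc1
F6 | step 3 | 5-(bromomethyl)-2-(4-methoxyphenyl)-1-benzofuran | COc1ccc(-c2cc3cc(CBr)ccc3o2)cc1
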